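Retrosynthesis: the enyne cap, the C10 acetate and the C12 bromide are taken back to a bicyclic 4,6-dione (C10 and C12 as ketones); C8–C9 and C11–C12 are then cut together, which opens both rings to one acyclic bis-ether.
Enabling feature: C10, the acetoxy carbon of ring B (oxocane), lies between C9 (which carries the oxygen of ring A, the tetrahydrofuran) and C11; as a ketone both its α-carbons are nucleophiles, C8 is a primary CH2 beside C7–O and C12 is an acyl carbon beside C13–O.
Forward: C6–C8 from (R)-glyceraldehyde acetonide, C4–C5 by allylation, C9–C11 as a methallyl ether, C12–C15 from (S)-2-bromobutanoic acid, C3 from iodoform, C1–C2 by Sonogashira coupling; one base-mediated operation then closes ring A (C8–C9) and ring B (C11–C12) in that order.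
Stereochemistry: C7 from the chiral pool, C6 by Felkin-controlled allylation, C13 by SN2 inversion, C9 by the bicyclic constraint, C10 and C12 by catalyst-controlled reduction of the dione, C12 inverted when bromide enters.
Key step: step 12
Remark: locants C1–C15 follow the linear carbon chain of the target (C1 = terminal alkyne carbon, C15 = methyl of the ethyl group); bicyclic names use 2,8-dioxabicyclo[5.2.1]decane numbering.

Step 1
Reactants: 1 (R)-2,2-dimethyl-1,3-dioxolane-4-carbaldehyde; 2 allyl bromide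
Product: 3 (S)-1-[(R)-2,2-dimethyl-1,3-dioxolan-4-yl]but-3-en-1-ol
Conditions: Zn, THF/sat. aq NH4Cl, 0 °C → rt
Reagents that add atoms: none
Why: Barbier-type zinc allylation of an α-alkoxy aldehyde; Felkin–Anh (non-chelation) attack should favour the anti adduct and so set C6 as S next to the chiral-pool centre C7.

Step 2
Reactants: 3 (S)-1-[(R)-2,2-dimethyl-1,3-dioxolan-4-yl]but-3-en-1-ol; 4 3-chloro-2-methylprop-1-ene
Product: 5 (R)-2,2-dimethyl-4-[(S)-1-(2-methylallyloxy)but-3-en-1-yl]-1,3-dioxolane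
Conditions: NaH, Bu4NI (cat.), THF/DMF, 0 °C → rt
Reagents that add atoms: none
Why: Williamson etherification of the C6 alkoxide; the methallyl group is a base-stable latent acetonyl unit (C9–C11).

Step 3
Reactants: 5 (R)-2,2-dimethyl-4-[(S)-1-(2-methylallyloxy)but-3-en-1-yl]-1,3-dioxolane
Product: 6 (2R,3S)-3-(2-methylallyloxy)hex-5-ene-1,2-diol
Conditions: AcOH/H2O (4:1), 40 °C
Reagents that add atoms: none
Why: Acid hydrolysis of the acetonide frees the C7/C8 diol while the ethers and both alkenes should be untouched.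

Step 4
Reactants: 6 (2R,3S)-3-(2-methylallyloxy)hex-5-ene-1,2-diol
Product: 7 (2R,3S)-3-(2-methylallyloxy)-1-(trityloxy)hex-5-en-2-ol
Conditions: Ph3CCl, Et3N, DMAP (cat.), CH2Cl2, rt
Reagents that add atoms: trityl chloride ClC(c1ccccc1)(c1ccccc1)c1ccccc1
Why: Selective tritylation of the primary (C8) hydroxyl on steric grounds leaves only the C7 hydroxyl free and, unlike a silyl group, cannot migrate in the next basic step.

Step 5
Reactants: 7 (2R,3S)-3-(2-methylallyloxy)-1-(trityloxy)hex-5-en-2-ol; 8 (S)-2-bromobutanoic acid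
Product: 9 (R)-2-{[(2R,3S)-3-(2-methylallyloxy)-1-(trityloxy)hex-5-en-2-yl]oxy}butanoic acid
Conditions: NaH (3 equiv), THF/DMF, 0 → 50 °C; then aq citric acid
Reagents that add atoms: none
Why: Williamson etherification with an α-bromo carboxylate (as in the muramic acid synthesis); SN2 displacement with inversion turns the (S)-bromide into the (R)-configured C13 ether centre.

Step 6
Reactants: 9 (R)-2-{[(2R,3S)-3-(2-methylallyloxy)-1-(trityloxy)hex-5-en-2-yl]oxy}butanoic acid
Product: 10 (R)-N-methoxy-N-methyl-2-{[(2R,3S)-3-(2-methylallyloxy)-1-(trityloxy)hex-5-en-2-yl]oxy}butanamide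
Conditions: CDI, CH2Cl2, rt; then MeNH(OMe)·HCl
Reagents that add atoms: N,O-dimethylhydroxylamine hydrochloride CNOC.Cl
Why: Weinreb amide formation through the acyl imidazole, a mild coupling that should not epimerise C13.

Step 7
Reactants: 10 (R)-N-methoxy-N-methyl-2-{[(2R,3S)-3-(2-methylallyloxy)-1-(trityloxy)hex-5-en-2-yl]oxy}butanamide
Product: 11 (R)-N-methoxy-N-methyl-2-{[(2R,3S)-5-oxo-3-(2-oxopropoxy)-1-(trityloxy)pentan-2-yl]oxy}butanamide
Conditions: O3, CH2Cl2/MeOH, −78 °C; then Me2S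
Reagents that add atoms: ozone [O-][O+]=O
Why: Ozonolysis with reductive work-up cleaves both terminal alkenes at once, unveiling the C10 methyl ketone from the methallyl ether and the C4 aldehyde from the allyl group.

Step 8
Reactants: 11 (R)-N-methoxy-N-methyl-2-{[(2R,3S)-5-oxo-3-(2-oxopropoxy)-1-(trityloxy)pentan-2-yl]oxy}butanamide
Product: 12 (R)-2-{[(2R,3S,5E)-6-iodo-3-(2-oxopropoxy)-1-(trityloxy)hex-5-en-2-yl]oxy}-N-methoxy-N-methylbutanamide
Conditions: CrCl2, CHI3, THF, 0 °C → rt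
Reagents that add atoms: iodoform IC(I)I
Why: Takai olefination, selective for the aldehyde over the ketone and the amide, builds the (E)-vinyl iodide (C3=C4).

Step 9
Reactants: 12 (R)-2-{[(2R,3S,5E)-6-iodo-3-(2-oxopropoxy)-1-(trityloxy)hex-5-en-2-yl]oxy}-N-methoxy-N-methylbutanamide; 13 ethynyltriisopropylsilane
Product: 14 (R)-N-methoxy-N-methyl-2-{[(2R,3S,5E)-3-(2-oxopropoxy)-8-(triisopropylsilyl)-1-(trityloxy)oct-5-en-7-yn-2-yl]oxy}butanamide
Conditions: Pd(PPh3)4 (cat.), CuI (cat.), i-Pr2NH, THF, rt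
Reagents that add atoms: none
Why: Sonogashira coupling with retention of the E geometry installs C1–C2 as a silyl-protected enyne that should tolerate the later base, hydride-transfer and acid steps.

Step 10
Reactants: 14 (R)-N-methoxy-N-methyl-2-{[(2R,3S,5E)-3-(2-oxopropoxy)-8-(triisopropylsilyl)-1-(trityloxy)oct-5-en-7-yn-2-yl]oxy}butanamide
Product: 15 (R)-2-{[(2R,3S,5E)-1-hydroxy-3-(2-oxopropoxy)-8-(triisopropylsilyl)oct-5-en-7-yn-2-yl]oxy}-N-methoxy-N-methylbutanamide
Conditions: CSA (cat.), MeOH/CH2Cl2, 0 °C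
Reagents that add atoms: none
Why: Acid-catalysed solvolysis of the trityl ether frees the primary C8 hydroxyl.

Step 11
Reactants: 15 (R)-2-{[(2R,3S,5E)-1-hydroxy-3-(2-oxopropoxy)-8-(triisopropylsilyl)oct-5-en-7-yn-2-yl]oxy}-N-methoxy-N-methylbutanamide
Product: 16 (R)-2-{[(2S,3S,5E)-1-iodo-3-(2-oxopropoxy)-8-(triisopropylsilyl)oct-5-en-7-yn-2-yl]oxy}-N-methoxy-N-methylbutanamide
Conditions: I2, PPh3, imidazole, CH2Cl2, 0 °C → rt
Reagents that add atoms: iodine II
Why: Appel-type (Garegg–Samuelsson) iodination turns C8 into the primary electrophile for the cyclisation; the spatial arrangement at C7 is unchanged (its descriptor changes only through the CIP rank of iodine).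

Step 12
Reactants: 16 (R)-2-{[(2S,3S,5E)-1-iodo-3-(2-oxopropoxy)-8-(triisopropylsilyl)oct-5-en-7-yn-2-yl]oxy}-N-methoxy-N-methylbutanamide
Product: 18 (1R,3R,7R,9S)-3-ethyl-9-[(2E)-5-(triisopropylsilyl)pent-2-en-4-yn-1-yl]-2,8-dioxabicyclo[5.2.1]decane-4,6-dione, via ring-A acetyl Weinreb amide 17 (not isolated)
Conditions: KN(SiMe3)2 (2.2 equiv, in two portions), THF (0.005 M), −78 → 0 °C; aq NH4Cl
Reagents that add atoms: none
Why: Proposed new method: the potassium enolate on the ring-oxygen side of the acetonyl ketone (C9; the C9 and C11 enolates interconvert by proton transfer through ketone not yet deprotonated) displaces the primary iodide at C8 to form C8–C9 and ring A, and the second portion of base then enolises the methyl group (C11), which acylates the Weinreb amide carbon C12 to form C11–C12 and ring B, the sequence ending in the stabilised 1,3-diketonate. The closest known reaction types are the intramolecular alkylation of α-alkoxy carbonyl enolates used for cyclic ethers and the crossed Claisen (Dieckmann-type) acylation of ketone enolates by Weinreb amides; new are their union in one operation and the eight-membered acylation. Ring A closes in the 5-(enolexo)-exo-tet mode and ring B in the 8-(enolendo)-exo-trig mode, the latter helped because both arms sit cis on the freshly formed tetrahydrofuran. The only new stereocentre, C9, is set by the ring constraint: only the epimer with the C9 acyl arm cis to the C7 ether arm can bridge, and the trans epimer is returned through its C9 enolate. The step needs C-alkylation at C9 before any acylation, which the fast five-membered displacement of iodide at −78 °C against the slow attack on the amide should secure, and it needs C13 to stay intact, which the low acidity of the amide α-hydrogen relative to the ketone α-hydrogens should secure.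

Step 13
Reactants: 18 (1R,3R,7R,9S)-3-ethyl-9-[(2E)-5-(triisopropylsilyl)pent-2-en-4-yn-1-yl]-2,8-dioxabicyclo[5.2.1]decane-4,6-dione
Product: 19 (1R,3R,4R,6R,7R,9S)-3-ethyl-9-[(2E)-5-(triisopropylsilyl)pent-2-en-4-yn-1-yl]-2,8-dioxabicyclo[5.2.1]decane-4,6-diol
Conditions: RuCl[(R,R)-TsDPEN](p-cymene) (cat.), HCO2H/Et3N (5:2), CH2Cl2, rt
Reagents that add atoms: none
Why: Noyori–Ikariya asymmetric transfer hydrogenation of a 1,3-diketone, a reaction type known to give anti-1,3-diols under catalyst control and to spare alkenes and alkynes; both carbonyls sit between a CH2 and an α-oxygenated ring carbon, so one catalyst antipode (taken as the (R,R) complex, with the α-oxygenated carbon as the large group) should set C10 and C12 in the same sense.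

Step 14
Reactants: 19 (1R,3R,4R,6R,7R,9S)-3-ethyl-9-[(2E)-5-(triisopropylsilyl)pent-2-en-4-yn-1-yl]-2,8-dioxabicyclo[5.2.1]decane-4,6-diol
Product: 21 (1R,3R,4S,6R,7R,9S)-4-bromo-3-ethyl-9-[(2E)-5-(triisopropylsilyl)pent-2-en-4-yn-1-yl]-2,8-dioxabicyclo[5.2.1]decan-6-yl acetate, via cyclic orthoacetate 20 (not isolated)
Conditions: MeC(OMe)3, PPTS (cat.), CH2Cl2, rt; then AcBr, 0 °C
Reagents that add atoms: trimethyl orthoacetate CC(OC)(OC)OC; acetyl bromide CC(Br)=O
Why: Sharpless-type one-pot conversion of a diol into an acetoxy bromide through the cyclic orthoacetate and its 1,3-dioxan-2-ylium ion; bromide should open at C12 with inversion from the open exo face (the rear side of C10 is shielded by ring A), leaving the acetate on C10 with retention.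

Step 15
Reactants: 21 (1R,3R,4S,6R,7R,9S)-4-bromo-3-ethyl-9-[(2E)-5-(triisopropylsilyl)pent-2-en-4-yn-1-yl]-2,8-dioxabicyclo[5.2.1]decan-6-yl acetate
Product: 22 (1R,3R,4S,6R,7R,9S)-4-bromo-3-ethyl-9-[(2E)-pent-2-en-4-yn-1-yl]-2,8-dioxabicyclo[5.2.1]decan-6-yl acetate
Conditions: Bu4NF, AcOH, THF, 0 °C
Reagents that add atoms: none
Why: Fluoride-mediated protodesilylation of the alkynylsilane, buffered with acetic acid to spare the acetate and the secondary bromide, should give the target.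

Compound list
1 | (R)-2,2-dimethyl-1,3-dioxolane-4-carbaldehyde | O=C[C@H]1COC(C)(C)O1 | starting material
2 | allyl bromide | C=CCBr | starting material
3 | (S)-1-[(R)-2,2-dimethyl-1,3-dioxolan-4-yl]but-3-en-1-ol | C=CC[C@H](O)[C@H]1COC(C)(C)O1 | intermediate
4 | 3-chloro-2-methylprop-1-ene (methallyl chloride) | C=C(C)CCl | starting material
5 | (R)-2,2-dimethyl-4-[(S)-1-(2-methylallyloxy)but-3-en-1-yl]-1,3-dioxolane | C=CC[C@H](OCC(C)=C)[C@H]1COC(C)(C)O1 | intermediate
6 | (2R,3S)-3-(2-methylallyloxy)hex-5-ene-1,2-diol | C=CC[C@H](OCC(C)=C)[C@H](O)CO | intermediate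
7 | (2R,3S)-3-(2-methylallyloxy)-1-(trityloxy)hex-5-en-2-ol | C=CC[C@H](OCC(C)=C)[C@H](O)COC(c1ccccc1)(c1ccccc1)c1ccccc1 | intermediate
8 | (S)-2-bromobutanoic acid | CC[C@H](Br)C(=O)O | starting material
9 | (R)-2-{[(2R,3S)-3-(2-methylallyloxy)-1-(trityloxy)hex-5-en-2-yl]oxy}butanoic acid | C=CC[C@H](OCC(C)=C)[C@@H](COC(c1ccccc1)(c1ccccc1)c1ccccc1)O[C@H](CC)C(=O)O | intermediate
10 | (R)-N-methoxy-N-methyl-2-{[(2R,3S)-3-(2-methylallyloxy)-1-(trityloxy)hex-5-en-2-yl]oxy}butanamide | C=CC[C@H](OCC(C)=C)[C@@H](COC(c1ccccc1)(c1ccccc1)c1ccccc1)O[C@H](CC)C(=O)N(C)OC | intermediate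
11 | (R)-N-methoxy-N-methyl-2-{[(2R,3S)-5-oxo-3-(2-oxopropoxy)-1-(trityloxy)pentan-2-yl]oxy}butanamide | O=CC[C@H](OCC(C)=O)[C@@H](COC(c1ccccc1)(c1ccccc1)c1ccccc1)O[C@H](CC)C(=O)N(C)OC | intermediate
12 | (R)-2-{[(2R,3S,5E)-6-iodo-3-(2-oxopropoxy)-1-(trityloxy)hex-5-en-2-yl]oxy}-N-methoxy-N-methylbutanamide | I/C=C/C[C@H](OCC(C)=O)[C@@H](COC(c1ccccc1)(c1ccccc1)c1ccccc1)O[C@H](CC)C(=O)N(C)OC | intermediate
13 | ethynyltriisopropylsilane | C#C[Si](C(C)C)(C(C)C)C(C)C | starting material
14 | (R)-N-methoxy-N-methyl-2-{[(2R,3S,5E)-3-(2-oxopropoxy)-8-(triisopropylsilyl)-1-(trityloxy)oct-5-en-7-yn-2-yl]oxy}butanamide | CC(C)[Si](C(C)C)(C(C)C)C#C/C=C/C[C@H](OCC(C)=O)[C@@H](COC(c1ccccc1)(c1ccccc1)c1ccccc1)O[C@H](CC)C(=O)N(C)OC | intermediate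
15 | (R)-2-{[(2R,3S,5E)-1-hydroxy-3-(2-oxopropoxy)-8-(triisopropylsilyl)oct-5-en-7-yn-2-yl]oxy}-N-methoxy-N-methylbutanamide | CC(C)[Si](C(C)C)(C(C)C)C#C/C=C/C[C@H](OCC(C)=O)[C@@H](CO)O[C@H](CC)C(=O)N(C)OC | intermediate
16 | (R)-2-{[(2S,3S,5E)-1-iodo-3-(2-oxopropoxy)-8-(triisopropylsilyl)oct-5-en-7-yn-2-yl]oxy}-N-methoxy-N-methylbutanamide | CC(C)[Si](C(C)C)(C(C)C)C#C/C=C/C[C@H](OCC(C)=O)[C@@H](CI)O[C@H](CC)C(=O)N(C)OC | intermediate
17 | (R)-2-{[(2S,3R,5R)-5-acetyl-2-[(2E)-5-(triisopropylsilyl)pent-2-en-4-yn-1-yl]oxolan-3-yl]oxy}-N-methoxy-N-methylbutanamide (ring A closed; 2,3-trans, 3,5-cis) | CC(C)[Si](C(C)C)(C(C)C)C#C/C=C/C[C@@H]1O[C@@H](C(C)=O)C[C@H]1O[C@H](CC)C(=O)N(C)OC | intermediate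
18 | (1R,3R,7R,9S)-3-ethyl-9-[(2E)-5-(triisopropylsilyl)pent-2-en-4-yn-1-yl]-2,8-dioxabicyclo[5.2.1]decane-4,6-dione | CC(C)[Si](C(C)C)(C(C)C)C#C/C=C/C[C@@H]1O[C@@H]2C[C@H]1O[C@H](CC)C(=O)CC2=O | intermediate
19 | (1R,3R,4R,6R,7R,9S)-3-ethyl-9-[(2E)-5-(triisopropylsilyl)pent-2-en-4-yn-1-yl]-2,8-dioxabicyclo[5.2.1]decane-4,6-diol | CC(C)[Si](C(C)C)(C(C)C)C#C/C=C/C[C@@H]1O[C@@H]2C[C@H]1O[C@H](CC)[C@H](O)C[C@H]2O | intermediate
20 | cyclic orthoacetate of 19 (2-methoxy-2-methyl-1,3-dioxane spanning the C10 and C12 oxygens; orthoester carbon unspecified) | CC(C)[Si](C(C)C)(C(C)C)C#C/C=C/C[C@@H]1O[C@@H]2C[C@H]1O[C@H](CC)[C@H]3C[C@H]2OC(C)(OC)O3 | intermediate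
21 | (1R,3R,4S,6R,7R,9S)-4-bromo-3-ethyl-9-[(2E)-5-(triisopropylsilyl)pent-2-en-4-yn-1-yl]-2,8-dioxabicyclo[5.2.1]decan-6-yl acetate | CC(C)[Si](C(C)C)(C(C)C)C#C/C=C/C[C@@H]1O[C@@H]2C[C@H]1O[C@H](CC)[C@@H](Br)C[C@H]2OC(C)=O | intermediate
22 | (1R,3R,4S,6R,7R,9S)-4-bromo-3-ethyl-9-[(2E)-pent-2-en-4-yn-1-yl]-2,8-dioxabicyclo[5.2.1]decan-6-yl acetate | C#C/C=C/C[C@@H]1O[C@@H]2C[C@H]1O[C@H](CC)[C@@H](Br)C[C@H]2OC(C)=O | target

Total step count: 15. Longest linear sequence: 15 steps (from 1).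

Steps most likely to fail

Step 12 (Proposed new method). What may go wrong: acylation of the amide by the C9 enolate (seven-membered Claisen closure) before the alkylation, stalling after ring A because the eight-membered acylation is slow, or epimerisation at C13 by excess base. Fallback, all known chemistry: starting from 16, a single equivalent of KN(SiMe3)2 at −78 °C is used so that the ring-A ketone 17 is isolated (intramolecular enolate alkylation). Kinetic enolisation of its methyl group (LiN(i-Pr)2, Me3SiCl, −78 °C) gives the trimethylsilyl enol ether F1, and i-Bu2AlH at −78 °C reduces the Weinreb amide to the aldehyde F2. MgBr2·OEt2 then promotes a chelation-controlled intramolecular Mukaiyama aldol addition that closes ring B and gives the hydroxy ketone F3, with the C12 hydroxyl syn to the C13 oxygen. Hydroxyl-directed 1,3-anti reduction with Me4NBH(OAc)3 returns to the route at diol 19, so that 18 and step 13 are bypassed.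

Step 13. What may go wrong: reversed or poor facial selectivity if the ring conformation opposes the catalyst, or enolisation of the β-diketone slowing hydride transfer so that mono-reduced or 1,3-syn material builds up. Fallback: substrate-directed instead of catalyst-controlled reduction. From 18, Me4NBH(OAc)3 in MeCN/AcOH delivers hydride intramolecularly, first from the boron-bound enol and then from the first-formed hydroxyl (1,3-anti), and arrives again at 19; this makes no new compound (F0).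

Step 14. What may go wrong: opening of the dioxanylium ion at C10 instead of C12, participation of the ring-B oxygen at C12 (retention or ring contraction), or elimination. Fallback: stepwise differentiation from 19. Et3SiCl/imidazole at low temperature silylates the more exposed exo hydroxyl at C10 to give the mono(triethylsilyl) ether F4. CBr4/P(n-C8H17)3 in toluene converts the free C12 hydroxyl into the bromide with inversion, giving the bromo silyl ether F5. HF·pyridine frees the C10 alcohol F6, and Ac2O/DMAP/pyridine then gives 21, where the route is rejoined.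

Further compounds
F1 | step 12 | (R)-N-methoxy-N-methyl-2-{[(2S,3R,5R)-2-[(2E)-5-(triisopropylsilyl)pent-2-en-4-yn-1-yl]-5-[1-(trimethylsilyloxy)ethenyl]oxolan-3-yl]oxy}butanamide | CC(C)[Si](C(C)C)(C(C)C)C#C/C=C/C[C@@H]1O[C@@H](C(=C)O[Si](C)(C)C)C[C@H]1O[C@H](CC)C(=O)N(C)OC
F2 | step 12 | (R)-2-{[(2S,3R,5R)-2-[(2E)-5-(triisopropylsilyl)pent-2-en-4-yn-1-yl]-5-[1-(trimethylsilyloxy)ethenyl]oxolan-3-yl]oxy}butanal | CC(C)[Si](C(C)C)(C(C)C)C#C/C=C/C[C@@H]1O[C@@H](C(=C)O[Si](C)(C)C)C[C@H]1O[C@H](CC)C=O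
F3 | step 12 | (1R,3R,4R,7R,9S)-3-ethyl-4-hydroxy-9-[(2E)-5-(triisopropylsilyl)pent-2-en-4-yn-1-yl]-2,8-dioxabicyclo[5.2.1]decan-6-one | CC(C)[Si](C(C)C)(C(C)C)C#C/C=C/C[C@@H]1O[C@@H]2C[C@H]1O[C@H](CC)[C@H](O)CC2=O
F0 | step 13 | none | none
F4 | step 14 | (1R,3R,4R,6R,7R,9S)-3-ethyl-6-(triethylsilyloxy)-9-[(2E)-5-(triisopropylsilyl)pent-2-en-4-yn-1-yl]-2,8-dioxabicyclo[5.2.1]decan-4-ol | CC(C)[Si](C(C)C)(C(C)C)C#C/C=C/C[C@@H]1O[C@@H]2C[C@H]1O[C@H](CC)[C@H](O)C[C@H]2O[Si](CC)(CC)CC
F5 | step 14 | (1R,3R,4S,6R,7R,9S)-4-bromo-3-ethyl-6-(triethylsilyloxy)-9-[(2E)-5-(triisopropylsilyl)pent-2-en-4-yn-1-yl]-2,8-dioxabicyclo[5.2.1]decane | CC(C)[Si](C(C)C)(C(C)C)C#C/C=C/C[C@@H]1O[C@@H]2C[C@H]1O[C@H](CC)[C@@H](Br)C[C@H]2O[Si](CC)(CC)CC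
F6 | step 14 | (1R,3R,4S,6R,7R,9S)-4-bromo-3-ethyl-9-[(2E)-5-(triisopropylsilyl)pent-2-en-4-yn-1-yl]-2,8-dioxabicyclo[5.2.1]decan-6-ol | CC(C)[Si](C(C)C)(C(C)C)C#C/C=C/C[C@@H]1O[C@@H]2C[C@H]1O[C@H](CC)[C@@H](Br)C[C@H]2O
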